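**Retrosynthetic overview**
- The skeleton is cut once, at the biaryl bond between C6' of the epicatechin-type ring B and C2' of the epigallocatechin-type ring B; the last step is a single global hydrogenolysis.
- Both of these carbons are innately nucleophilic arene positions. The catechol of the epicatechin half is oxidised to its o-quinone, so that C6' becomes the β-carbon of an enedione (an aryl cation, i.e. vinylogous enolonium, equivalent), and the tris(benzyloxy)phenyl ring of the epigallocatechin half attacks it.
- Quinone precursor: (−)-epicatechin with ring A and the 3-OH capped as benzyl carbonates (one pot, catechol masked transiently as a boronate). Nucleophile: (−)-epigallocatechin, penta-O-benzylated, ring A blocked by 6,8-dibromination.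
- No ring is built: rings A, C and B of both halves and all four stereocentres (2R,3R twice) come intact from the two commercial tea catechins; only the biaryl axis is new.

Assumption: the SMILES fixes the four stereocentres but not the sense of the biaryl axis, so the compound as drawn is the target; if step 4 gives both atropisomers they are separated after step 5 (Sephadex LH-20 or reversed-phase HPLC).

**Step 1**
Reactants: 1 (−)-epicatechin
Product: 4 3,5,7-tris-O-(benzyloxycarbonyl)-(−)-epicatechin, via catechol phenylboronate 2 (not isolated), via tris-carbonate phenylboronate 3 (not isolated)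
Conditions: PhB(OH)2 (1.05 equiv), THF, rt, concentrate; then CbzCl (3.5 equiv), iPr2NEt, DMAP (cat.), CH2Cl2, 0 °C; then pinacol, EtOAc/H2O, rt
Reagents that add atoms: benzyl chloroformate, O=C(Cl)OCc1ccccc1; phenylboronic acid, OB(O)c1ccccc1 (its atoms are in 2 and 3 only)
Why: Transient boronic ester protection followed by DMAP-catalysed acylation: phenylboronic acid condenses only with the catechol pair, the three remaining hydroxyls become benzyl carbonates (which also deactivate ring A and cap the 3-OH against later attack on the quinone), and transesterification to pinacol frees the catechol; no stereocentre is touched.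

**Step 2**
Reactants: 5 (−)-epigallocatechin
Product: 6 5,7,3',4',5'-penta-O-benzyl-(−)-epigallocatechin
Conditions: BnBr (5.5 equiv), K2CO3 (6 equiv), DMF, Ar, −20 °C → rt
Reagents that add atoms: benzyl bromide, BrCc1ccccc1
Why: Williamson ether synthesis in which K2CO3 deprotonates only the five phenols, so the secondary 3-OH stays free and C2 and C3 are untouched.

**Step 3**
Reactants: 6 5,7,3',4',5'-penta-O-benzyl-(−)-epigallocatechin
Product: 7 6,8-dibromo-5,7,3',4',5'-penta-O-benzyl-(−)-epigallocatechin
Conditions: NBS (2.05 equiv), CH2Cl2, dark, −40 → 0 °C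
Reagents that add atoms: N-bromosuccinimide, O=C1CCC(=O)N1Br
Why: Electrophilic aromatic bromination goes first to C8 and then to C6 of the phloroglucinol-type ring A (three activating oxygens), which outpaces the tris(benzyloxy) ring B, so the only nucleophilic arene CH left is C2'/C6' of ring B (the two are equivalent).

**Step 4**
Reactants: 4 3,5,7-tris-O-(benzyloxycarbonyl)-(−)-epicatechin; 7 6,8-dibromo-5,7,3',4',5'-penta-O-benzyl-(−)-epigallocatechin (1.3 equiv)
Product: 9 protected biaryl (C6' of the epicatechin half bonded to C2' of the epigallocatechin half), via o-quinone 8 (not isolated)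
Conditions: Ag2O (2 equiv), CH2Cl2, 0 °C, 15 min, filter under Ar; then 7, Sc(OTf)3 (10 mol%), CH2Cl2/(CF3)2CHOH 4:1, −40 → 0 °C
Reagents that add atoms: none
Why: Proposed new method: Ag2O dehydrogenates the catechol of 4 to o-quinone 8, which turns C6' from a nucleophilic arene carbon (para to the 3'-OH) into the β-carbon of an enedione, and chelation of the 1,2-dicarbonyl by Sc(OTf)3 in hexafluoroisopropanol lets the only free arene position of 7 (ortho and para to two ether oxygens) add there in Friedel–Crafts fashion before tautomerisation restores the catechol; the closest known reactions are the acid-catalysed hydroarylation of quinones and quinone monoacetals by alkoxyarenes and the C6'-selective attack of carbon nucleophiles on catechin ring-B quinones in tea-pigment formation, and no stereocentre is formed or touched, only the biaryl axis.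

**Step 5**
Reactants: 9 protected biaryl
Product: 10 degalloyl theasinensin F
Conditions: H2 (1 atm), Pd(OH)2/C, Et3N (2.2 equiv), THF/MeOH/H2O, rt
Reagents that add atoms: none
Why: Heterogeneous hydrogenolysis cleaves the five benzyl ethers and three benzyl carbonates (with loss of CO2) and reduces both aryl bromides with Et3N taking up the HBr, while the cyclic benzylic C2–O1 bonds of flavans survive these conditions, so the four stereocentres are kept.

**Compound list**
1 | (−)-epicatechin, (2R,3R)-2-(3,4-dihydroxyphenyl)chromane-3,5,7-triol | Oc1cc(O)c2c(c1)O[C@H](c1ccc(O)c(O)c1)[C@H](O)C2 | starting material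
2 | 3',4'-O-(phenylboranediyl)-(−)-epicatechin (cyclic phenylboronic ester of the catechol, 2R,3R) | Oc1cc(O)c2c(c1)O[C@H](c1ccc3OB(c4ccccc4)Oc3c1)[C@H](O)C2 | intermediate (not isolated)
3 | 3,5,7-tris-O-(benzyloxycarbonyl)-3',4'-O-(phenylboranediyl)-(−)-epicatechin (2R,3R) | O=C(OCc1ccccc1)Oc1cc(OC(=O)OCc3ccccc3)c2c(c1)O[C@H](c1ccc3OB(c4ccccc4)Oc3c1)[C@H](OC(=O)OCc1ccccc1)C2 | intermediate (not isolated)
4 | 3,5,7-tris-O-(benzyloxycarbonyl)-(−)-epicatechin (free 3',4'-catechol, 2R,3R) | O=C(OCc1ccccc1)Oc1cc(OC(=O)OCc3ccccc3)c2c(c1)O[C@H](c1ccc(O)c(O)c1)[C@H](OC(=O)OCc1ccccc1)C2 | intermediate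
5 | (−)-epigallocatechin, (2R,3R)-2-(3,4,5-trihydroxyphenyl)chromane-3,5,7-triol | Oc1cc(O)c2c(c1)O[C@H](c1cc(O)c(O)c(O)c1)[C@H](O)C2 | starting material
6 | 5,7,3',4',5'-penta-O-benzyl-(−)-epigallocatechin (3-OH free, 2R,3R) | c1ccccc1COc1cc(OCc3ccccc3)c2c(c1)O[C@H](c1cc(OCc3ccccc3)c(OCc3ccccc3)c(OCc3ccccc3)c1)[C@H](O)C2 | intermediate
7 | 6,8-dibromo-5,7,3',4',5'-penta-O-benzyl-(−)-epigallocatechin (2R,3R) | c1ccccc1COc1c(Br)c(OCc3ccccc3)c2c(c1Br)O[C@H](c1cc(OCc3ccccc3)c(OCc3ccccc3)c(OCc3ccccc3)c1)[C@H](O)C2 | intermediate
8 | o-quinone of 4, (2R,3R)-2-(3,4-dioxocyclohexa-1,5-dien-1-yl)chromane-3,5,7-triyl tribenzyl tricarbonate | O=C(OCc1ccccc1)Oc1cc(OC(=O)OCc3ccccc3)c2c(c1)O[C@H](C1=CC(=O)C(=O)C=C1)[C@H](OC(=O)OCc1ccccc1)C2 | intermediate (not isolated)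
9 | protected biaryl: epicatechin half (3,5,7-tris-O-benzyloxycarbonyl, free 3',4'-catechol) joined through its C6' to C2' of the epigallocatechin half (6,8-dibromo, 5,7,3',4',5'-penta-O-benzyl, 3-OH free); 2R,3R in both halves | O=C(OCc1ccccc1)Oc1cc(OC(=O)OCc3ccccc3)c2c(c1)O[C@H](c1cc(O)c(O)cc1-c1c([C@H]3Oc4c(Br)c(OCc5ccccc5)c(Br)c(OCc5ccccc5)c4C[C@H]3O)cc(OCc5ccccc5)c(OCc5ccccc5)c1OCc5ccccc5)[C@H](OC(=O)OCc1ccccc1)C2 | intermediate
10 | degalloyl theasinensin F | Oc1cc(O)c2c(c1)O[C@H](c1cc(O)c(O)cc1-c1c([C@H]3Oc4cc(O)cc(O)c4C[C@H]3O)cc(O)c(O)c1O)[C@H](O)C2 | target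

**Step count and risks**
Total step count: 5. Longest linear sequence: 4 steps (5 → 6 → 7 → 9 → 10).

Most likely to fail, first: step 4. Arene 7 is hindered and only moderately nucleophilic, and quinone 8 can isomerise to its quinone methide (loss of C2 configuration), add at C5' instead of C6', or oxidise the product. The fallback replaces the aryl ether donor by a free phenol that adds through its para carbon without Lewis acid, the mode in which tea catechins couple, and needs a different epigallocatechin building block. It sets out from 5. Ph2CCl2 and K2CO3 in MeCN give 3',4'-O-(diphenylmethylene)-(−)-epigallocatechin F1; the cyclic ketal leaves one ring-B phenol free but makes oxidation of that ring to a quinone impossible. NBS (2 equiv) in THF at −78 °C blocks ring A and gives 6,8-dibromo-3',4'-O-(diphenylmethylene)-(−)-epigallocatechin F2. F2 is added to quinone 8 (made from 4 with Ag2O as in step 4) in MeCN/(CF3)2CHOH at −20 °C to give the phenolic biaryl F3, bonded from C6' of the epicatechin half to C2' of the other half, para to the free 5'-OH (attack at the ortho carbon C6' would lead to the same final product). H2, Pd(OH)2/C and Et3N then remove the ketal, the carbonates and the bromines, and the route is rejoined at 10.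

Second: step 1. The boronate may not survive the acylation (over-acylated catechol), or the hindered 3-OH may be acylated incompletely. The fallback uses an isolated, acid-labile ketal instead of the transient boronate. It sets out from 1. Ph2CCl2 and K2CO3 in MeCN give 3',4'-O-(diphenylmethylene)-(−)-epicatechin F4. CbzCl, iPr2NEt and DMAP give 3,5,7-tris-O-(benzyloxycarbonyl)-3',4'-O-(diphenylmethylene)-(−)-epicatechin F5. CF3CO2H/H2O in CH2Cl2 at rt hydrolyses the ketal without touching the benzyl carbonates, and the route is rejoined at 4.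

Third: step 2. The free pyrogallol is easily air-oxidised and C-benzylated under base, so the yield may collapse. The fallback never exposes the free polyphenolate. It sets out from 5. Ac2O in pyridine gives the air-stable 3,5,7,3',4',5'-hexa-O-acetyl-(−)-epigallocatechin F6. K2CO3 and BnBr in DMF/MeOH then release each phenoxide by methanolysis in the presence of BnBr, so it is benzylated at once, while the 3-acetate is methanolysed to the free alcohol, and the route is rejoined at 6.

**Further compounds**
F1 | step 4 | 3',4'-O-(diphenylmethylene)-(−)-epigallocatechin | Oc1cc(O)c2c(c1)O[C@H](c1cc(O)c3OC(c4ccccc4)(c4ccccc4)Oc3c1)[C@H](O)C2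
F2 | step 4 | 6,8-dibromo-3',4'-O-(diphenylmethylene)-(−)-epigallocatechin | Oc1c(Br)c(O)c2c(c1Br)O[C@H](c1cc(O)c3OC(c4ccccc4)(c4ccccc4)Oc3c1)[C@H](O)C2
F3 | step 4 | phenolic biaryl: epicatechin half as in 9 joined through C6' to C2' of 6,8-dibromo-3',4'-O-(diphenylmethylene)-(−)-epigallocatechin | O=C(OCc1ccccc1)Oc1cc(OC(=O)OCc3ccccc3)c2c(c1)O[C@H](c1cc(O)c(O)cc1-c1c([C@H]3Oc4c(Br)c(O)c(Br)c(O)c4C[C@H]3O)cc(O)c6OC(c5ccccc5)(c5ccccc5)Oc16)[C@H](OC(=O)OCc1ccccc1)C2
F4 | step 1 | 3',4'-O-(diphenylmethylene)-(−)-epicatechin | Oc1cc(O)c2c(c1)O[C@H](c1ccc3OC(c4ccccc4)(c4ccccc4)Oc3c1)[C@H](O)C2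
F5 | step 1 | 3,5,7-tris-O-(benzyloxycarbonyl)-3',4'-O-(diphenylmethylene)-(−)-epicatechin | O=C(OCc1ccccc1)Oc1cc(OC(=O)OCc3ccccc3)c2c(c1)O[C@H](c1ccc3OC(c4ccccc4)(c4ccccc4)Oc3c1)[C@H](OC(=O)OCc1ccccc1)C2
F6 | step 2 | 3,5,7,3',4',5'-hexa-O-acetyl-(−)-epigallocatechin | CC(=O)Oc1cc(OC(C)=O)c2c(c1)O[C@H](c1cc(OC(C)=O)c(OC(C)=O)c(OC(C)=O)c1)[C@H](OC(C)=O)C2
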